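The cyclohexenone is closed last between C5 and C6 by a Ni/Cr-mediated Nozaki–Hiyama–Kishi cyclization of an acyclic (Z)-iodoalkene onto an α,β-epoxy aldehyde. Numbering: C6 = ring ketone, C1 = farnesylated epoxide carbon, C2 = epoxide CH, C3 = carbinol, C4=C5 = enone alkene, C7 = CH2O. The step exploits two cis relationships, C3/C6 on the C1–C2 oxirane and C3/iodine on the C4=C5 alkene, and should tolerate the epoxide, skipped triene and ester. The precursor already holds every stereocenter: C1/C2 from a Sharpless epoxidation, C3 by Felkin–Anh relay from them, and the side-chain carbinol from (S)-mevalonolactone, whose CH2OSiEt3 arm is oxidized to the acid afterwards.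

Key step: step 14

Assumption: (S)-mevalonolactone (15), 4-methoxybenzyl chloromethyl ether (6) and tributyl(trimethylsilyl)stannane (11) are taken as purchasable; 25 is carried as a mixture of C6 epimers because step 15 removes that center.

Step 1
Reactants: 1 prop-2-yn-1-ol; 2 (2E,6E)-farnesyl bromide
Product: 3 (5E,9E)-6,10,14-trimethylpentadeca-5,9,13-trien-2-yn-1-ol
Conditions: CuI (20 mol%), K2CO3, DMF, rt
Reagents that add atoms: none
Why: Copper-catalysed alkynylation of the primary allylic bromide (copper acetylide SN2 coupling) should give the linear skipped enyne with the (E,E) geometry of 2 retained.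

Step 2
Reactants: 3 (5E,9E)-6,10,14-trimethylpentadeca-5,9,13-trien-2-yn-1-ol
Product: 5 (2Z,5E,9E)-3-iodo-6,10,14-trimethylpentadeca-2,5,9,13-tetraen-1-ol, via cyclic alkenylaluminate 4 (not isolated)
Conditions: Red-Al, THF, 0 °C to rt; then I2, THF, −78 °C
Reagents that add atoms: iodine, II
Why: Hydroxyl-directed trans-hydroalumination of the propargylic alcohol puts aluminium on C1 cis to the C3 oxygen, and iodinolysis with retention should give the (Z)-3-iodoallylic alcohol that later fixes C3 and C6 cis on the oxirane.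

Step 3
Reactants: 5 (2Z,5E,9E)-3-iodo-6,10,14-trimethylpentadeca-2,5,9,13-tetraen-1-ol; 6 4-methoxybenzyl chloromethyl ether
Product: 8 (2Z,5E,9E)-3-{[(4-methoxybenzyl)oxy]methyl}-6,10,14-trimethylpentadeca-2,5,9,13-tetraen-1-ol, via dilithio species 7 (not isolated)
Conditions: n-BuLi (1 equiv), then t-BuLi (2 equiv), THF, −78 °C; then 6, −78 to −20 °C
Reagents that add atoms: none
Why: Deprotonation and iodine–lithium exchange with retention give an alkenyllithium that should be alkylated at carbon by the α-chloro ether much faster than the lithium alkoxide, installing C6 as its PMB ether while the C3 alcohol stays free.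

Step 4
Reactants: 8 (2Z,5E,9E)-3-{[(4-methoxybenzyl)oxy]methyl}-6,10,14-trimethylpentadeca-2,5,9,13-tetraen-1-ol
Product: 9 [(2R,3S)-3-{[(4-methoxybenzyl)oxy]methyl}-3-[(2E,6E)-3,7,11-trimethyldodeca-2,6,10-trien-1-yl]oxiran-2-yl]methanol
Conditions: Ti(Oi-Pr)4 (10 mol%), D-(−)-diisopropyl tartrate (12 mol%), t-BuOOH, 4 Å MS, CH2Cl2, −20 °C
Reagents that add atoms: tert-butyl hydroperoxide, CC(C)(C)OO
Why: Sharpless asymmetric epoxidation of a 3,3-disubstituted allylic alcohol; the D-(−)-tartrate catalyst should deliver oxygen to the face that makes the carbinol-bearing oxirane carbon (R), setting C1 and C2, and only the allylic alkene reacts.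

Step 5
Reactants: 9 [(2R,3S)-3-{[(4-methoxybenzyl)oxy]methyl}-3-[(2E,6E)-3,7,11-trimethyldodeca-2,6,10-trien-1-yl]oxiran-2-yl]methanol
Product: 10 (2S,3S)-3-{[(4-methoxybenzyl)oxy]methyl}-3-[(2E,6E)-3,7,11-trimethyldodeca-2,6,10-trien-1-yl]oxirane-2-carbaldehyde
Conditions: Dess–Martin periodinane, NaHCO3, CH2Cl2, 0 °C to rt
Reagents that add atoms: none
Why: Dess–Martin oxidation of the primary 2,3-epoxy alcohol under buffered conditions should give the epoxy aldehyde without touching the oxirane or the alkenes.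

Step 6
Reactants: 1 prop-2-yn-1-ol; 11 tributyl(trimethylsilyl)stannane
Product: 12 (Z)-2-(tributylstannyl)-3-(trimethylsilyl)prop-2-en-1-ol
Conditions: Pd(PPh3)4 (3 mol%), THF, 65 °C
Reagents that add atoms: none
Why: Palladium-catalysed silylstannation of a terminal alkyne is a syn addition that places silicon on the terminal and tin on the internal carbon, so Si (future C5) and Sn (future C4) are cis.

Step 7
Reactants: 12 (Z)-2-(tributylstannyl)-3-(trimethylsilyl)prop-2-en-1-ol; 10 (2S,3S)-3-{[(4-methoxybenzyl)oxy]methyl}-3-[(2E,6E)-3,7,11-trimethyldodeca-2,6,10-trien-1-yl]oxirane-2-carbaldehyde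
Product: 14 (1R,2Z)-1-[(2R,3S)-3-{[(4-methoxybenzyl)oxy]methyl}-3-[(2E,6E)-3,7,11-trimethyldodeca-2,6,10-trien-1-yl]oxiran-2-yl]-2-[(trimethylsilyl)methylidene]propane-1,3-diol, via dilithio reagent 13 (not isolated)
Conditions: 12 (1.5 equiv), MeLi (3.1 equiv), THF, −78 to −30 °C; then 10, −78 °C
Reagents that add atoms: none
Why: Tin–lithium exchange with retention gives the C4 alkenyllithium, whose 1,2-addition to the α,β-epoxy aldehyde should follow the Felkin–Anh model (oxirane C–O anti to the nucleophile, reinforced by the cis CH2OPMB group) and give the erythro C3 carbinol.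

Step 8
Reactants: 15 (S)-mevalonolactone
Product: 18 (3S)-3-methyl-3,5-bis[(triethylsilyl)oxy]pentanoic acid, via lithium mevalonate 16 (not isolated), via tris-TES derivative 17 (not isolated)
Conditions: LiOH, THF/H2O, rt, evaporate; TESOTf, 2,6-lutidine, CH2Cl2, 0 °C; K2CO3 (cat.), MeOH/H2O, 0 °C, citric acid to pH 5
Reagents that add atoms: lithium hydroxide, [Li+].[OH-]; triethylsilyl trifluoromethanesulfonate, CC[Si](CC)(CC)OS(=O)(=O)C(F)(F)F
Why: Saponification of the lactone, exhaustive silylation and selective solvolysis of the labile silyl ester should give the acid; the stereocenter comes from the chiral pool and is not touched.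

Step 9
Reactants: 14 (the diol from step 7); 18 (3S)-3-methyl-3,5-bis[(triethylsilyl)oxy]pentanoic acid
Product: 19 (2Z)-2-{(R)-hydroxy[(2R,3S)-3-{[(4-methoxybenzyl)oxy]methyl}-3-[(2E,6E)-3,7,11-trimethyldodeca-2,6,10-trien-1-yl]oxiran-2-yl]methyl}-3-(trimethylsilyl)prop-2-en-1-yl (3S)-3-methyl-3,5-bis[(triethylsilyl)oxy]pentanoate
Conditions: EDC·HCl, DMAP (cat.), CH2Cl2, 0 °C
Reagents that add atoms: none
Why: Carbodiimide (Steglich-type) esterification should acylate the primary allylic C7 hydroxyl selectively over the hindered secondary C3 hydroxyl flanked by the oxirane and the trisubstituted alkene.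

Step 10
Reactants: 19 (the C7 ester from step 9)
Product: 20 C3 O-tert-butyldimethylsilyl ether of 19
Conditions: TBSOTf, 2,6-lutidine, CH2Cl2, −78 to −40 °C
Reagents that add atoms: tert-butyldimethylsilyl trifluoromethanesulfonate, CC(C)(C)[Si](C)(C)OS(=O)(=O)C(F)(F)F
Why: Silyl triflate silylation of the only free hydroxyl under lutidine buffering should protect C3–OH without opening the epoxide.

Step 11
Reactants: 20 (the C3 silyl ether from step 10)
Product: 21 (Z)-alkenyl iodide: 20 with iodine in place of the trimethylsilyl group on C5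
Conditions: N-iodosuccinimide, MeCN/ClCH2CN (4:1), 0 °C to rt, dark
Reagents that add atoms: N-iodosuccinimide, O=C1CCC(=O)N1I
Why: Electrophilic ipso-iododesilylation of the vinylsilane through the β-silyl cation should replace silicon by iodine with retention of the alkene geometry, keeping iodine cis to C3.

Step 12
Reactants: 21 (the alkenyl iodide from step 11)
Product: 22 primary alcohol: 21 with C6–OH in place of the PMB ether
Conditions: DDQ, CH2Cl2/pH 7 phosphate buffer, 0 °C
Reagents that add atoms: none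
Why: Oxidative cleavage of the p-methoxybenzyl ether by DDQ under buffered conditions should free the C6 hydroxyl while the silyl ethers, alkenyl iodide and epoxide remain.

Step 13
Reactants: 22 (the C6 alcohol from step 12)
Product: 23 α,β-epoxy aldehyde: 22 with C6 as the formyl group on the quaternary oxirane carbon C1
Conditions: Dess–Martin periodinane, NaHCO3, CH2Cl2, 0 °C to rt
Reagents that add atoms: none
Why: Dess–Martin oxidation of the neopentyl-type primary alcohol should give the non-enolizable aldehyde, so C1 cannot epimerize.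

Step 14
Reactants: 23 (the (Z)-iodoalkene epoxy aldehyde from step 13)
Product: 25 [(1S,5R,6R)-5-[(tert-butyldimethylsilyl)oxy]-2-hydroxy-1-[(2E,6E)-3,7,11-trimethyldodeca-2,6,10-trien-1-yl]-7-oxabicyclo[4.1.0]hept-3-en-4-yl]methyl (3S)-3-methyl-3,5-bis[(triethylsilyl)oxy]pentanoate (both C2 epimers of the bicycle = C6 of the route numbering), via alkenylchromium(III) species 24 (not isolated)
Conditions: CrCl2 (8 equiv), NiCl2 (2 mol%), DMSO/THF, rt, 0.005 M
Reagents that add atoms: none
Why: Ni(0) formed in situ adds oxidatively to the C5–I bond with retention and transmetalates to Cr(III), and the alkenylchromium 24 then adds to the C6 aldehyde to form the C5–C6 bond. The closest known reaction type is the intramolecular Nozaki–Hiyama–Kishi cyclization of an alkenyl iodide onto an aldehyde, used for cyclohexenols and larger rings. The six-membered carbocycle closes in a 6-exo-trig mode. The only new stereocenter is the C6 carbinol; it is not controlled and need not be, since step 15 oxidizes it, while C1, C2, C3 and the side-chain center are not touched. The step needs chemoselective addition to the aldehyde in the presence of two ester-type carbonyl sites, an oxirane and an allylic ester, which the non-basic, aldehyde-selective organochromium reagent should provide. Reach is secured by the (Z)-alkene and the cis-oxirane, which hold C5 and C6 on the same side of C3, and high dilution suppresses intermolecular coupling.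

Step 15
Reactants: 25 (the cyclohexenol from step 14, both C6 epimers)
Product: 26 [(1R,5R,6R)-5-[(tert-butyldimethylsilyl)oxy]-2-oxo-1-[(2E,6E)-3,7,11-trimethyldodeca-2,6,10-trien-1-yl]-7-oxabicyclo[4.1.0]hept-3-en-4-yl]methyl (3S)-3-methyl-3,5-bis[(triethylsilyl)oxy]pentanoate
Conditions: Dess–Martin periodinane, NaHCO3, CH2Cl2, 0 °C to rt
Reagents that add atoms: none
Why: Dess–Martin oxidation of the secondary allylic alcohol should converge both C6 epimers on the epoxy enone, which cannot aromatize because C1 is quaternary.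

Step 16
Reactants: 26 (the epoxy enone from step 15)
Product: 27 aldehyde: 26 with the side-chain CH2OSiEt3 converted to CHO [(3S)-3-methyl-5-oxo-3-[(triethylsilyl)oxy]pentanoate ester]
Conditions: (COCl)2, DMSO, CH2Cl2, −78 to −35 °C; then Et3N, −78 to 0 °C
Reagents that add atoms: none
Why: Under Swern conditions the unhindered primary triethylsilyl ether should be converted directly into the alkoxysulfonium ion and then the aldehyde, while the secondary TBS and tertiary TES ethers are too hindered to react, so a lactonization-prone free δ-hydroxy ester is never formed.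

Step 17
Reactants: 27 (the aldehyde from step 16)
Product: 28 (3S)-5-{[(1R,5R,6R)-5-[(tert-butyldimethylsilyl)oxy]-2-oxo-1-[(2E,6E)-3,7,11-trimethyldodeca-2,6,10-trien-1-yl]-7-oxabicyclo[4.1.0]hept-3-en-4-yl]methoxy}-3-methyl-5-oxo-3-[(triethylsilyl)oxy]pentanoic acid
Conditions: NaClO2, NaH2PO4, 2-methyl-2-butene, t-BuOH/H2O, 0 °C
Reagents that add atoms: sodium chlorite, [Na+].[O-]Cl=O
Why: Pinnick oxidation should convert the aldehyde into the acid, with excess 2-methyl-2-butene scavenging hypochlorous acid so that the triene and enone survive.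

Step 18
Reactants: 28 (the silylated acid from step 17)
Product: 29 (3S)-3-hydroxy-5-{[(1R,5R,6R)-5-hydroxy-2-oxo-1-[(2E,6E)-3,7,11-trimethyldodeca-2,6,10-trien-1-yl]-7-oxabicyclo[4.1.0]hept-3-en-4-yl]methoxy}-3-methyl-5-oxopentanoic acid (target)
Conditions: HF·pyridine, pyridine, THF, 0 °C to rt
Reagents that add atoms: none
Why: Buffered fluoride desilylation should remove the secondary TBS and tertiary TES ethers without base, avoiding opening of the epoxy enone or acyl migration.

Compound list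
1 | prop-2-yn-1-ol | C#CCO | starting material
2 | (2E,6E)-farnesyl bromide | CC(C)=CCC/C(C)=C/CC/C(C)=C/CBr | starting material
3 | (5E,9E)-6,10,14-trimethylpentadeca-5,9,13-trien-2-yn-1-ol | CC(C)=CCC/C(C)=C/CC/C(C)=C/CC#CCO | intermediate
4 | cyclic sodium alkenyl(alkoxy)bis(2-methoxyethoxy)aluminate of 3 (Al on C1, cis to the C3 oxygen) | [Na+].COCCO[Al-]1(OCCOC)OC/C=C1/C/C=C(C)/CC/C=C(C)/CCC=C(C)C | intermediate
5 | (2Z,5E,9E)-3-iodo-6,10,14-trimethylpentadeca-2,5,9,13-tetraen-1-ol | CC(C)=CCC/C(C)=C/CC/C(C)=C/C/C(I)=C/CO | intermediate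
6 | 4-methoxybenzyl chloromethyl ether | COc1ccc(COCCl)cc1 | starting material
7 | dilithio species of 5 (O–Li and C–Li in place of O–H and C–I, geometry retained) | CC(C)=CCC/C(C)=C/CC/C(C)=C/C/C([Li])=C/CO[Li] | intermediate
8 | (2Z,5E,9E)-3-{[(4-methoxybenzyl)oxy]methyl}-6,10,14-trimethylpentadeca-2,5,9,13-tetraen-1-ol | CC(C)=CCC/C(C)=C/CC/C(C)=C/C/C(COCc1ccc(OC)cc1)=C/CO | intermediate
9 | [(2R,3S)-3-{[(4-methoxybenzyl)oxy]methyl}-3-[(2E,6E)-3,7,11-trimethyldodeca-2,6,10-trien-1-yl]oxiran-2-yl]methanol | CC(C)=CCC/C(C)=C/CC/C(C)=C/C[C@@]1(COCc2ccc(OC)cc2)O[C@@H]1CO | intermediate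
10 | (2S,3S)-3-{[(4-methoxybenzyl)oxy]methyl}-3-[(2E,6E)-3,7,11-trimethyldodeca-2,6,10-trien-1-yl]oxirane-2-carbaldehyde | CC(C)=CCC/C(C)=C/CC/C(C)=C/C[C@@]1(COCc2ccc(OC)cc2)O[C@@H]1C=O | intermediate
11 | tributyl(trimethylsilyl)stannane | CCCC[Sn](CCCC)(CCCC)[Si](C)(C)C | starting material
12 | (Z)-2-(tributylstannyl)-3-(trimethylsilyl)prop-2-en-1-ol | C[Si](C)(C)/C=C(/CO)[Sn](CCCC)(CCCC)CCCC | intermediate
13 | dilithio reagent from 12 (O–Li and C–Li in place of O–H and C–Sn, Si cis to Li) | C[Si](C)(C)/C=C(/CO[Li])[Li] | intermediate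
14 | (1R,2Z)-1-[(2R,3S)-3-{[(4-methoxybenzyl)oxy]methyl}-3-[(2E,6E)-3,7,11-trimethyldodeca-2,6,10-trien-1-yl]oxiran-2-yl]-2-[(trimethylsilyl)methylidene]propane-1,3-diol | CC(C)=CCC/C(C)=C/CC/C(C)=C/C[C@@]1(COCc2ccc(OC)cc2)O[C@@H]1[C@H](O)/C(CO)=C\[Si](C)(C)C | intermediate
15 | (S)-mevalonolactone, (4S)-4-hydroxy-4-methyltetrahydro-2H-pyran-2-one | O=C1C[C@@](C)(O)CCO1 | starting material
16 | lithium (3S)-3,5-dihydroxy-3-methylpentanoate | [Li+].[O-]C(=O)C[C@@](C)(O)CCO | intermediate
17 | triethylsilyl (3S)-3-methyl-3,5-bis[(triethylsilyl)oxy]pentanoate | CC[Si](CC)(CC)OC(=O)C[C@@](C)(O[Si](CC)(CC)CC)CCO[Si](CC)(CC)CC | intermediate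
18 | (3S)-3-methyl-3,5-bis[(triethylsilyl)oxy]pentanoic acid | OC(=O)C[C@@](C)(O[Si](CC)(CC)CC)CCO[Si](CC)(CC)CC | intermediate
19 | C7 ester of 14 with 18, C3–OH free, (Z)-vinylsilane | CC(C)=CCC/C(C)=C/CC/C(C)=C/C[C@@]1(COCc2ccc(OC)cc2)O[C@@H]1[C@H](O)/C(COC(=O)C[C@@](C)(O[Si](CC)(CC)CC)CCO[Si](CC)(CC)CC)=C\[Si](C)(C)C | intermediate
20 | C3 O-tert-butyldimethylsilyl ether of 19 | CC(C)=CCC/C(C)=C/CC/C(C)=C/C[C@@]1(COCc2ccc(OC)cc2)O[C@@H]1[C@H](O[Si](C)(C)C(C)(C)C)/C(COC(=O)C[C@@](C)(O[Si](CC)(CC)CC)CCO[Si](CC)(CC)CC)=C\[Si](C)(C)C | intermediate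
21 | (Z)-alkenyl iodide from 20 (iodine on C5, cis to C3) | CC(C)=CCC/C(C)=C/CC/C(C)=C/C[C@@]1(COCc2ccc(OC)cc2)O[C@@H]1[C@H](O[Si](C)(C)C(C)(C)C)/C(COC(=O)C[C@@](C)(O[Si](CC)(CC)CC)CCO[Si](CC)(CC)CC)=C\I | intermediate
22 | C6 primary alcohol from 21 (PMB removed) | CC(C)=CCC/C(C)=C/CC/C(C)=C/C[C@@]1(CO)O[C@@H]1[C@H](O[Si](C)(C)C(C)(C)C)/C(COC(=O)C[C@@](C)(O[Si](CC)(CC)CC)CCO[Si](CC)(CC)CC)=C\I | intermediate
23 | α,β-epoxy aldehyde (C6 formyl on the (2R,3R)-oxirane) with the (Z)-iodoalkene | CC(C)=CCC/C(C)=C/CC/C(C)=C/C[C@@]1(C=O)O[C@@H]1[C@H](O[Si](C)(C)C(C)(C)C)/C(COC(=O)C[C@@](C)(O[Si](CC)(CC)CC)CCO[Si](CC)(CC)CC)=C\I | intermediate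
24 | alkenylchromium(III) dichloride from 23 (Cr on C5, cis to C3) | CC(C)=CCC/C(C)=C/CC/C(C)=C/C[C@@]1(C=O)O[C@@H]1[C@H](O[Si](C)(C)C(C)(C)C)/C(COC(=O)C[C@@](C)(O[Si](CC)(CC)CC)CCO[Si](CC)(CC)CC)=C\[Cr](Cl)Cl | intermediate
25 | cyclohexenol: (1S,5R,6R)-7-oxabicyclo[4.1.0]hept-3-ene with 2-OH (both epimers), 5-OTBS, 1-farnesyl and the 4-CH2 ester of 18 | CC(C)=CCC/C(C)=C/CC/C(C)=C/C[C@@]12O[C@@H]1[C@H](O[Si](C)(C)C(C)(C)C)C(COC(=O)C[C@@](C)(O[Si](CC)(CC)CC)CCO[Si](CC)(CC)CC)=CC2O | intermediate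
26 | epoxy enone: 2-oxo analogue of 25, (1R,5R,6R) | CC(C)=CCC/C(C)=C/CC/C(C)=C/C[C@@]12O[C@@H]1[C@H](O[Si](C)(C)C(C)(C)C)C(COC(=O)C[C@@](C)(O[Si](CC)(CC)CC)CCO[Si](CC)(CC)CC)=CC2=O | intermediate
27 | side-chain aldehyde from 26, (3S)-3-methyl-5-oxo-3-[(triethylsilyl)oxy]pentanoate ester | CC(C)=CCC/C(C)=C/CC/C(C)=C/C[C@@]12O[C@@H]1[C@H](O[Si](C)(C)C(C)(C)C)C(COC(=O)C[C@@](C)(O[Si](CC)(CC)CC)CC=O)=CC2=O | intermediate
28 | bis-silylated acid: 29 with C3 O-TBS and side-chain O-TES | CC(C)=CCC/C(C)=C/CC/C(C)=C/C[C@@]12O[C@@H]1[C@H](O[Si](C)(C)C(C)(C)C)C(COC(=O)C[C@@](C)(O[Si](CC)(CC)CC)CC(=O)O)=CC2=O | intermediate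
29 | (3S)-3-hydroxy-5-{[(1R,5R,6R)-5-hydroxy-2-oxo-1-[(2E,6E)-3,7,11-trimethyldodeca-2,6,10-trien-1-yl]-7-oxabicyclo[4.1.0]hept-3-en-4-yl]methoxy}-3-methyl-5-oxopentanoic acid | CC(C)=CCC/C(C)=C/CC/C(C)=C/C[C@@]12O[C@@H]1[C@H](O)C(COC(=O)C[C@@](C)(O)CC(=O)O)=CC2=O | target

Total step count: 18. Longest linear sequence: 16 (steps 1–5, 7, 9–18); steps 6 and 8 make the two side fragments.

Steps most likely to fail

Step 14. Cr(II) may reduce the α,β-epoxy aldehyde by electron transfer and open the oxirane, or intermolecular coupling may compete, before the hindered trisubstituted C–I bond is activated. The fallback sets out from 23 and avoids both the aldehyde and chromium. Chlorite oxidation gives the epoxy acid F1, and 2,2'-dipyridyl disulfide with PPh3 converts it into the S-2-pyridyl thioester F2. A Ni-catalysed, Cp2ZrCl2/Zn-mediated intramolecular coupling of the alkenyl iodide with the thioester then closes the same C5–C6 bond. It comes back at enone 26, so steps 14 and 15 are both replaced.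

Step 11. Electrophilic iodine may attack the electron-rich trisubstituted alkenes of the farnesyl chain faster than the allylically oxygenated vinylsilane, or rotation in the β-silyl cation may erode the alkene geometry. The fallback sets out from 14 and uses the cis C3–OH/SiMe3 arrangement instead of an electrophile. Copper(I) tert-butoxide (THF/DMF, rt) promotes 1,4 C(sp2)→O silyl migration to a (Z)-alkenylcopper, which iodine at −78 °C traps as the O-trimethylsilyl iodide F3. Mild aqueous acid on work-up gives the iodo diol F4. Esterification with 18 under the conditions of step 9 gives the iodo ester F5, and silylation as in step 10 comes back at 21.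

Step 7. Facial selectivity in the addition may be poor if chelated transition states compete with the Felkin–Anh one, giving the C3 epimer. The fallback sets out from 19 carried as the C3 epimer mixture. Dess–Martin oxidation gives the α,β-epoxy enone F6. Chelation-controlled reduction with Zn(BH4)2 (Et2O, −20 °C), which gives erythro alcohols from α,β-epoxy ketones, then comes back at 19 as a single epimer.

Further compounds
F1 | step 14 | epoxy acid: 23 with C6 as CO2H | CC(C)=CCC/C(C)=C/CC/C(C)=C/C[C@@]1(C(O)=O)O[C@@H]1[C@H](O[Si](C)(C)C(C)(C)C)/C(COC(=O)C[C@@](C)(O[Si](CC)(CC)CC)CCO[Si](CC)(CC)CC)=C\I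
F2 | step 14 | S-2-pyridyl thioester of F1 | CC(C)=CCC/C(C)=C/CC/C(C)=C/C[C@@]1(C(=O)Sc2ccccn2)O[C@@H]1[C@H](O[Si](C)(C)C(C)(C)C)/C(COC(=O)C[C@@](C)(O[Si](CC)(CC)CC)CCO[Si](CC)(CC)CC)=C\I
F3 | step 11 | (Z)-iodoalkene with C3 O-trimethylsilyl ether and free C7–OH | CC(C)=CCC/C(C)=C/CC/C(C)=C/C[C@@]1(COCc2ccc(OC)cc2)O[C@@H]1[C@H](O[Si](C)(C)C)/C(CO)=C\I
F4 | step 11 | (Z)-iodo diol: 14 with iodine in place of SiMe3 | CC(C)=CCC/C(C)=C/CC/C(C)=C/C[C@@]1(COCc2ccc(OC)cc2)O[C@@H]1[C@H](O)/C(CO)=C\I
F5 | step 11 | C7 ester of F4 with 18, C3–OH free | CC(C)=CCC/C(C)=C/CC/C(C)=C/C[C@@]1(COCc2ccc(OC)cc2)O[C@@H]1[C@H](O)/C(COC(=O)C[C@@](C)(O[Si](CC)(CC)CC)CCO[Si](CC)(CC)CC)=C\I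
F6 | step 7 | α,β-epoxy enone: 19 with C3 as ketone | CC(C)=CCC/C(C)=C/CC/C(C)=C/C[C@@]1(COCc2ccc(OC)cc2)O[C@@H]1C(=O)/C(COC(=O)C[C@@](C)(O[Si](CC)(CC)CC)CCO[Si](CC)(CC)CC)=C\[Si](C)(C)C
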